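The easy step came first: I read delta as fractions of its charge, since amber, red and blue hold less starting material than delta, and a fraction can be carried from one charge to another.

| flask | starting material | second substrate | free enzyme | temperature | remark | time |
|---|---|---|---|---|---|---|
| delta | 30 mM | 50 mM | 0.92 µM | 52 °C | run made earlier |  |
| amber | 20 mM | 50.0 mM | 0.92 µM |  | at 52 °C until 10 h, from then on at 37 °C | 30 h |
| red | 20 mM | 50.0 mM | 0.92 µM | 52 °C |  | 30 h |
| blue | 20 mM | 50.0 mM | 0.92 µM | 37 °C |  | 30 h |

delta run (percent of the starting material charged)

| time / h | product / % |
|---|---|
| 0.500 | 2.1 |
| 1.00 | 2.8 |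
| 2.50 | 4.7 |
| 6.00 | 8.2 |

(each reading ± 0.5 percentage points)

- what was read earlier has a scatter of 0.5 percentage points, one standard deviation
- the earlier runs do not show what temperature does; that part of a forecast is a guess

* the flask that comes out highest in amount of product, in percent of the starting material charged, or "all alike" when all lie within 1.5 percentage points (amber / red / blue / all alike)
* product at the end, in percent of the starting material charged, amber
* product at the end, in percent of the starting material charged, red
* product at the end, in percent of the starting material charged, blue

The free enzyme in amber, red and blue equals delta's, so nothing needed scaling there. But delta bends: it shows 2.1% at 0.500 h, yet 8.2% at 6.00 h. So I took the late stretch from 1.00 h to 6.00 h, where a scatter of 0.5 percentage points stands against a rise of 5.4 points.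

As the zero of my scale I took the plainest case: each part of the charge has the same chance per hour (pseudo-first-order in starting material), so the size of the charge drops out. Delta's late stretch then gives 0.0114 /h, and so 60.6 h for the quantity I carried, the charge clock: the time in which a flask turns half of what it still holds into product.

On that clock red, at delta's 52 °C, ends at 29.0%. That figure is my own. Blue and amber differ from red in temperature, which the earlier runs do not show, so I kept it as the zero to read them against.

The forecast named red highest, with amber 21%, red 30% and blue 16%, and warned: “if the early slowing is heat inactivation of the enzyme, blue could run much higher”. Its blue is the number that the usual doubling of rates with temperature gives from delta.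

The flasks gave amber 13.7%, red 11.6% and blue 36.9%, so blue came out highest.

    free enzyme → unfolded enzyme (k = 9.70 × 10⁻⁸ /s, Ea = 251 kJ/mol)
    starting material + free enzyme ⇌ starting complex (K = 15.0 /M, k = 350 /M/s, Ea = 43.0 kJ/mol, ΔH = −47.0 kJ/mol)
    second substrate + starting complex ⇌ ternary complex (K = 60.0 /M, k = 44.0 /M/s, Ea = 51.0 kJ/mol, ΔH = −59.0 kJ/mol)
    ternary complex → free enzyme + product (k = 0.720 /s, Ea = 76.0 kJ/mol)
    starting material ⇌ dormant form (K = 8.60, k = 1.70 × 10⁻⁵ /s, Ea = 99.0 kJ/mol, ΔH = 30.0 kJ/mol)
    (constants at 37 °C)

Read backwards from its end, blue's clock is 45.1 h, shorter than delta's, and red's is 169 h, longer than delta's. The neighbour of blue holds 2.30 µM of free enzyme, 2.50 times blue's charge, all else as in blue. Dividing blue's clock by that factor gave 18.0 h for the neighbour, and so 68.4% of product at 30 h. The neighbour gave 60.7%, less than that.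

(Readings and results are simulated from invented constants.)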